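After 1.00 min the dusk run's ledger of free monomer reads 55.1% still free, 6.2% in chains, and the remainder, 38.7%, lost outside chains. We read that lost entry as a second-order reaction of free monomer with protic impurity, and since the two are charged equally, lost over unlost should grow in proportion to time. The dusk reading then gives 1.58 min for the quench time, the time at which the lost and unlost parts of the charge stand equal. The spring run, with more pre-initiator, gives 1.58 min from its reading at 0.833 min, but at 2.50 min the dusk run gives 1.77 min and the spring run, with more monomer in chains, gives 2.06 min, a gap well beyond the scatter, so the quench time is a measure for the early readings and the lost entry does differ with the pre-initiator charge.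

in all of them: free monomer 0.80 M; stray impurity 45 mM
- dusk: protic impurity 0.80 M; pre-initiator 110 mM; run made earlier
- spring: protic impurity 0.80 M; pre-initiator 180 mM; run made earlier
- autumn: protic impurity 1.6 M; pre-initiator 80 mM; run made earlier
- flask: protic impurity 0.800 M; pre-initiator 80 mM; time 2.0 min

| run | time / min | monomer in chains / % | free monomer / % |
|---|---|---|---|
| dusk | 0.200 | 0 | 86.3 |
| dusk | 0.417 | 1.6 | 76.7 |
| dusk | 1.00 | 6.2 | 55.1 |
| dusk | 2.50 | 18.2 | 23.2 |
| spring | 0.333 | 2.1 | 80.2 |
| spring | 0.833 | 8.2 | 57.3 |
| spring | 1.50 | 19.4 | 35.3 |
| spring | 2.50 | 34.8 | 10.4 |
| autumn | 0.200 | 0.4 | 77.9 |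
| autumn | 0.417 | 1.0 | 59.6 |
| autumn | 1.00 | 2.9 | 31.9 |
| autumn | 2.50 | 5.8 | 8.7 |

(standard deviation of a reading: 0.5 percentage points)

- the average divides the monomer in chains by the number of chains begun, living and dead together
- the earlier runs do not show the number of chains; that part of a forecast is a guess

- average number of monomer units in a chain (chains begun, living or dead) at 2.0 min
- part of the free monomer that has reacted at 2.0 min

For the new flask at 2.0 min our lost entry is time over time plus quench time, 55.8%. For the chain entry we interpolate the dusk run to that time and scale it by pre-initiator in excess of stray impurity, which gives 7.65%. The books close with 36.6% free, so our c is 63.5%, and with no reading of the number of chains we put no figure on dp.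

The forecast gives dp 2 and c 61%, a c lower than ours, and says of its dp: “That gives dp about 2, which is largely a guess.”

The flask gives dp 6.40, which is 3.20 times the forecast's, and c 65.2%.

    initiator + stray impurity → spent initiator (k = 31.0 L mol⁻¹ s⁻¹)
    free monomer + living end → monomer in chains + living end, rate k2*[living end]*[free monomer] (k = 0.200 L mol⁻¹ s⁻¹)
    protic impurity + free monomer → quenched substrate (k = 0.0140 L mol⁻¹ s⁻¹)
    pre-initiator → initiator (k = 0.00660 s⁻¹)
    free monomer + initiator → living end + monomer in chains (k = 0.720 L mol⁻¹ s⁻¹)

At 2.00 min in this flask stray impurity uses initiator 2.2 times as fast as free monomer does, and spent initiator stands at 0.0309 M beside 0.0125 M of living end, and the 10.0% of monomer in chains divides among that living end alone to 6.40 units each. The quench time puts the lost entry at 55.8% against quenched substrate at 55.2% in this flask, and against 53.4% in the neighbour flask with 0.018 M of stray impurity, where monomer in chains reaches 18.1%.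

(The readings were computed with constants of no real substance; noise was put on by code.)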